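**Retrosynthetic overview**

1. The target is unmasked last by one hydrogenolysis of four benzyl ethers and one benzyl carbonate.
2. Enabling feature: the 1,4-diketone C4(=O)–C3H–C3''H–C4''(=O) that joins the two pyranone rings (rings C), each carbonyl sitting on a ring-A carbon ortho to the ring oxygen (O1, O1''). Both rings C are therefore opened at C4–C3 and C4''–C3'', giving an acyclic isomer: a C3≡C3'' alkyne whose two propargylic carbons (C2, C2'') each carry an aryl group and a 2-formylaryl ether.
3. Forward, one carbene-catalysed cascade closes the first ring C by alkyne hydroacylation and the second by Stetter addition; C3 and C3'' then settle trans to the fixed C2 and C2'' aryl groups.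
4. The bis-ether comes from a propargylic alcohol and the ring-A phenol (Mitsunobu, inversion, sets C2''). The alcohol comes from a terminal alkyne ether and a 4-formylphenyl carbonate (asymmetric alkynylation).
5. The terminal alkyne ether comes from a racemic propargylic acetate and the same phenol (copper-catalysed asymmetric propargylic etherification, sets C2). Rings A and B are bought; the two rings C are formed last, one after the other in the same flask.

Key step: step 7

Remark: in the two ligand-controlled steps (3 and 5) the ligand antipode written is the one taken to give the stated configuration; should a trial show the opposite sense, the mirror-image ligand is used and nothing else changes.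

**Route**

Step 1
Reactants: 1 2,4,6-trihydroxybenzaldehyde
Product: 2 2,4-bis(benzyloxy)-6-hydroxybenzaldehyde
Conditions: BnBr (2.1 equiv), K2CO3 (2.2 equiv), DMF, 0 °C to rt
Reagents that add atoms: benzyl bromide BrCc1ccccc1
Why: Williamson etherification; after the para and one ortho hydroxyl are benzylated, the remaining hydroxyl is hydrogen-bonded to the formyl group and should stay free.

Step 2
Reactants: 3 4-methoxybenzaldehyde; 4 ethynylmagnesium bromide
Product: 6 rac-1-(4-methoxyphenyl)prop-2-yn-1-yl acetate, via bromomagnesium propargylic alkoxide 5 (not isolated)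
Conditions: THF, 0 °C; then Ac2O (1.5 equiv), 0 °C to rt
Reagents that add atoms: acetic anhydride CC(=O)OC(C)=O
Why: Grignard 1,2-addition to the aldehyde followed by O-acetylation of the magnesium alkoxide in the same flask; the acetate is made racemic on purpose because step 3 is enantioconvergent.

Step 3
Reactants: 6 rac-1-(4-methoxyphenyl)prop-2-yn-1-yl acetate; 2 2,4-bis(benzyloxy)-6-hydroxybenzaldehyde
Product: 7 2,4-bis(benzyloxy)-6-{[(1S)-1-(4-methoxyphenyl)prop-2-yn-1-yl]oxy}benzaldehyde
Conditions: (CuOTf)2·C6H6 (5 mol%), (R,R)-Ph-pybox (10 mol%), i-Pr2NEt (1.5 equiv), CH2Cl2, −20 °C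
Reagents that add atoms: none
Why: Copper-catalysed asymmetric propargylic etherification: the copper acetylide loses acetate to a copper allenylidene that the phenoxide attacks at the γ-carbon inside the pybox pocket, so both enantiomers of 6 converge and the ligand sets C2; this ionisation-based method is chosen because the anisyl-bearing centre ionises too readily for a clean SN2 displacement.

Step 4
Reactants: 8 4-hydroxybenzaldehyde
Product: 9 benzyl 4-formylphenyl carbonate
Conditions: benzyl chloroformate (1.1 equiv), Et3N (1.2 equiv), CH2Cl2, 0 °C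
Reagents that add atoms: benzyl chloroformate O=C(Cl)OCc1ccccc1
Why: O-acylation of the phenol; the carbonate is electron-withdrawing (it makes this aldehyde the more electrophilic one in step 5 and suppresses ionisation of the derived carbinol in step 6) and is removable by hydrogenolysis.

Step 5
Reactants: 7 2,4-bis(benzyloxy)-6-{[(1S)-1-(4-methoxyphenyl)prop-2-yn-1-yl]oxy}benzaldehyde; 9 benzyl 4-formylphenyl carbonate
Product: 11 benzyl 4-[(1S,4R)-4-[3,5-bis(benzyloxy)-2-formylphenoxy]-1-hydroxy-4-(4-methoxyphenyl)but-2-yn-1-yl]phenyl carbonate, via methylzinc acetylide 10 (not isolated)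
Conditions: (R,R)-ProPhenol (20 mol%), Me2Zn (2.5 equiv), Ph3PO (40 mol%), toluene, 0 °C; then 9 (1.5 equiv), 0 °C to rt
Reagents that add atoms: none
Why: Dinuclear zinc–ProPhenol catalysed enantioselective alkynylation of an aryl aldehyde, with delivery to the Re face of 9 giving the (S)-carbinol under catalyst control; the formyl group of 7 should stay a spectator because it is a doubly ortho-oxygenated vinylogous carbonate and far less electrophilic than 9.

Step 6
Reactants: 11 benzyl 4-[(1S,4R)-4-[3,5-bis(benzyloxy)-2-formylphenoxy]-1-hydroxy-4-(4-methoxyphenyl)but-2-yn-1-yl]phenyl carbonate; 2 2,4-bis(benzyloxy)-6-hydroxybenzaldehyde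
Product: 12 benzyl 4-[(1R,4R)-1,4-bis[3,5-bis(benzyloxy)-2-formylphenoxy]-4-(4-methoxyphenyl)but-2-yn-1-yl]phenyl carbonate
Conditions: PPh3, DIAD, toluene, −20 °C to rt
Reagents that add atoms: none
Why: Mitsunobu etherification with inversion (1S to 1R) sets C2''; the acyloxy-substituted aryl group and the alkynyl group both disfavour ionisation of the oxyphosphonium, so SN2 attack by the acidic hydrogen-bonded phenol is expected to prevail.

Step 7
Reactants: 12 benzyl 4-[(1R,4R)-1,4-bis[3,5-bis(benzyloxy)-2-formylphenoxy]-4-(4-methoxyphenyl)but-2-yn-1-yl]phenyl carbonate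
Product: 15 benzyl 4-[(2S,3R)-5,7-bis(benzyloxy)-3-[(2S,3R)-5,7-bis(benzyloxy)-2-(4-methoxyphenyl)-4-oxochroman-3-yl]-4-oxochroman-2-yl]phenyl carbonate, via anisyl-side enone 13 (not isolated), via carbonate-side enone 14 (not isolated)
Conditions: 3-mesityl-4,5,6,7-tetrahydro-1,3-benzothiazol-3-ium perchlorate (20 mol%), K2CO3 (20 mol%), THF, 70 °C
Reagents that add atoms: none
Why: The thiazol-2-ylidene adds to one formyl group to give the acyl-anion-equivalent enaminol, which hydroacylates the tethered unactivated alkyne through a concerted Conia-ene-type transition state (6-exo-dig, syn delivery of acyl carbon and hydrogen) and closes the first pyranone ring as an (E)-3-ylidene chromanone (13 or 14); a second carbene then adds to the remaining formyl group and closes the second pyranone ring by intramolecular Stetter addition to the enone β-carbon (6-exo-trig), so that the C4–C3 and C4''–C3'' bonds, both rings C and the whole 1,4-diketone arise from an acyclic isomer. The closest known reactions are the carbene-catalysed hydroacylation–Stetter cascade of 2-(propargyloxy)benzaldehydes to 1,4-diketones and the classic intramolecular Stetter closure to chroman-4-ones. C3 and C3'' are both enolisable α-carbons and are expected to settle under the basic conditions to the thermodynamic arrangement, each trans (diequatorial) to the neighbouring 2-aryl group, whose configuration (C2, C2'') was fixed in steps 3 and 6 and is not touched, which leaves (2S,3R,2''S,3''R) as the only all-trans isomer. The step needs exo rather than endo attack on the alkyne, which the aryl–O–CH tether enforces, and it needs the Stetter closure to outrun base-induced aromatisation of 13 and 14 to flavones and retro-oxa-Michael opening, which substoichiometric heterogeneous K2CO3 and the intramolecular nature of the second closure should secure. A thiazolylidene with only one flanking N-aryl group is chosen because both formyl groups are doubly ortho-oxygenated, and either order of ring closure converges on 15.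

Step 8
Reactants: 15 benzyl 4-[(2S,3R)-5,7-bis(benzyloxy)-3-[(2S,3R)-5,7-bis(benzyloxy)-2-(4-methoxyphenyl)-4-oxochroman-3-yl]-4-oxochroman-2-yl]phenyl carbonate
Product: 16 (2S,3R)-5,7-dihydroxy-3-[(2S,3R)-5,7-dihydroxy-2-(4-hydroxyphenyl)-4-oxochroman-3-yl]-2-(4-methoxyphenyl)chroman-4-one
Conditions: H2 (1 atm), Pd/C (10 wt% Pd), EtOAc–MeOH, rt
Reagents that add atoms: none
Why: Hydrogenolysis of the four benzyl ethers and of the benzyl carbonate (the aryl hydrogen carbonate loses CO2) under neutral conditions, so no base is present to open the flavanone rings and epimerise C2 or C2''; the methyl ether and the hydrogen-bonded aryl ketones should be untouched.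

**Compound list**

1 | 2,4,6-trihydroxybenzaldehyde | O=Cc1c(O)cc(O)cc1O | starting material
2 | 2,4-bis(benzyloxy)-6-hydroxybenzaldehyde | O=Cc1c(O)cc(OCc2ccccc2)cc1OCc1ccccc1 | intermediate
3 | 4-methoxybenzaldehyde | COc1ccc(C=O)cc1 | starting material
4 | ethynylmagnesium bromide | C#C[Mg]Br | starting material
5 | bromomagnesium 1-(4-methoxyphenyl)prop-2-yn-1-olate (racemic) | COc1ccc(C(C#C)O[Mg]Br)cc1 | intermediate
6 | rac-1-(4-methoxyphenyl)prop-2-yn-1-yl acetate | COc1ccc(C(C#C)OC(C)=O)cc1 | intermediate
7 | 2,4-bis(benzyloxy)-6-{[(1S)-1-(4-methoxyphenyl)prop-2-yn-1-yl]oxy}benzaldehyde | COc1ccc([C@H](C#C)Oc2cc(OCc3ccccc3)cc(OCc3ccccc3)c2C=O)cc1 | intermediate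
8 | 4-hydroxybenzaldehyde | O=Cc1ccc(O)cc1 | starting material
9 | benzyl 4-formylphenyl carbonate | O=Cc1ccc(OC(=O)OCc2ccccc2)cc1 | intermediate
10 | methylzinc acetylide of 7 (terminal C–H replaced by C–ZnCH3, configuration unchanged) | COc1ccc([C@H](C#C[Zn]C)Oc2cc(OCc3ccccc3)cc(OCc3ccccc3)c2C=O)cc1 | intermediate
11 | benzyl 4-[(1S,4R)-4-[3,5-bis(benzyloxy)-2-formylphenoxy]-1-hydroxy-4-(4-methoxyphenyl)but-2-yn-1-yl]phenyl carbonate | COc1ccc([C@H](C#C[C@@H](O)c2ccc(OC(=O)OCc3ccccc3)cc2)Oc2cc(OCc3ccccc3)cc(OCc3ccccc3)c2C=O)cc1 | intermediate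
12 | benzyl 4-[(1R,4R)-1,4-bis[3,5-bis(benzyloxy)-2-formylphenoxy]-4-(4-methoxyphenyl)but-2-yn-1-yl]phenyl carbonate | COc1ccc([C@H](C#C[C@H](Oc2cc(OCc3ccccc3)cc(OCc3ccccc3)c2C=O)c2ccc(OC(=O)OCc3ccccc3)cc2)Oc2cc(OCc3ccccc3)cc(OCc3ccccc3)c2C=O)cc1 | intermediate
13 | benzyl 4-[(1S,2E)-1-[3,5-bis(benzyloxy)-2-formylphenoxy]-2-[(2R)-5,7-bis(benzyloxy)-2-(4-methoxyphenyl)-4-oxochroman-3-ylidene]ethyl]phenyl carbonate | COc1ccc([C@H]2Oc3cc(OCc4ccccc4)cc(OCc4ccccc4)c3C(=O)/C2=C/[C@H](Oc2cc(OCc3ccccc3)cc(OCc3ccccc3)c2C=O)c2ccc(OC(=O)OCc3ccccc3)cc2)cc1 | intermediate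
14 | benzyl 4-[(2R,3E)-5,7-bis(benzyloxy)-3-[(2S)-2-[3,5-bis(benzyloxy)-2-formylphenoxy]-2-(4-methoxyphenyl)ethylidene]-4-oxochroman-2-yl]phenyl carbonate | COc1ccc([C@H](/C=C2/C(=O)c3c(OCc4ccccc4)cc(OCc4ccccc4)cc3O[C@@H]2c2ccc(OC(=O)OCc3ccccc3)cc2)Oc2cc(OCc3ccccc3)cc(OCc3ccccc3)c2C=O)cc1 | intermediate
15 | benzyl 4-[(2S,3R)-5,7-bis(benzyloxy)-3-[(2S,3R)-5,7-bis(benzyloxy)-2-(4-methoxyphenyl)-4-oxochroman-3-yl]-4-oxochroman-2-yl]phenyl carbonate | COc1ccc([C@H]2Oc3cc(OCc4ccccc4)cc(OCc4ccccc4)c3C(=O)[C@@H]2[C@H]2C(=O)c3c(OCc4ccccc4)cc(OCc4ccccc4)cc3O[C@@H]2c2ccc(OC(=O)OCc3ccccc3)cc2)cc1 | intermediate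
16 | (2S,3R)-5,7-dihydroxy-3-[(2S,3R)-5,7-dihydroxy-2-(4-hydroxyphenyl)-4-oxochroman-3-yl]-2-(4-methoxyphenyl)chroman-4-one | COc1ccc([C@H]2Oc3cc(O)cc(O)c3C(=O)[C@@H]2[C@H]2C(=O)c3c(O)cc(O)cc3O[C@@H]2c2ccc(O)cc2)cc1 | target

**Step count and risks**

Total step count: 8. Longest linear sequence: 6 steps (steps 2, 3, 5, 6, 7 and 8, from 4-methoxybenzaldehyde).

Steps most likely to fail:

Step 7. Carbene addition to the doubly ortho-oxygenated formyl groups or hydroacylation of the hindered internal alkyne may be slow; base-induced aromatisation of the intermediate enone to a flavone, or retro-oxa-Michael scrambling of C2 and C2'', could then compete. The fallback divides the cascade and makes the first C–C bond with a metal. It sets out from 12. A nickel-catalysed reductive ynal cyclisation (Ni(cod)2, PBu3, Et3B, toluene, rt) should form the C4–C3 or the C4''–C3'' bond through an oxanickelacycle and give, after work-up, the anisyl-side allylic alcohol F1 and the carbonate-side allylic alcohol F2, each as a pair of carbinol epimers. Oxidation of these doubly activated alcohols (MnO2, CH2Cl2) should give the enones 13 and 14, now isolated. A classic intramolecular Stetter closure (3-benzyl-5-(2-hydroxyethyl)-4-methylthiazolium chloride, Et3N, dioxane, 60 °C) closes the second ring, and the route is rejoined at 15.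

Step 3. The hindered, hydrogen-bonded phenol may be a poor partner for the copper allenylidene, which could show as low conversion, competing C-alkylation of the electron-rich ring, or low enantiocontrol. The fallback replaces catalytic enantioconvergence by resolution plus inversion. It sets out from 6. Lipase-catalysed enantioselective alcoholysis (immobilised Candida antarctica lipase B, n-BuOH, MTBE, 30 °C) should release, by the usual size rule for this enzyme, (R)-1-(4-methoxyphenyl)prop-2-yn-1-ol F3 and leave the (S)-acetate. A Mitsunobu etherification of F3 with 2 (PPh3, DIAD, toluene, −20 °C) should then proceed with inversion and return to the route at 7. The terminal ethynyl group is the least cation-stabilising substituent this centre can carry, which is why the displacement is attempted at this stage.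

Step 5. The alkynylzinc may add to the ring-A formyl group of a second molecule of 7 (oligomerisation), or the large alkyne may erode facial control. The fallback masks the competing aldehyde. It sets out from 7. Condensation with tert-butylamine (MgSO4, CH2Cl2, rt) gives the N-tert-butyl imine of 7 F4. The same zinc–ProPhenol alkynylation of 9 then gives the imine-protected propargylic alcohol F5, and mild hydrolysis (aqueous citric acid, THF, rt) returns to the route at 11.

**Further compounds**

F1 | step 7 | anisyl-side allylic alcohol: 13 with the ring carbonyl as CH–OH, carbinol epimers | COc1ccc([C@H]2Oc3cc(OCc4ccccc4)cc(OCc4ccccc4)c3C(O)/C2=C/[C@H](Oc2cc(OCc3ccccc3)cc(OCc3ccccc3)c2C=O)c2ccc(OC(=O)OCc3ccccc3)cc2)cc1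
F2 | step 7 | carbonate-side allylic alcohol: 14 with the ring carbonyl as CH–OH, carbinol epimers | COc1ccc([C@H](/C=C2/C(O)c3c(OCc4ccccc4)cc(OCc4ccccc4)cc3O[C@@H]2c2ccc(OC(=O)OCc3ccccc3)cc2)Oc2cc(OCc3ccccc3)cc(OCc3ccccc3)c2C=O)cc1
F3 | step 3 | (R)-1-(4-methoxyphenyl)prop-2-yn-1-ol | COc1ccc([C@@H](C#C)O)cc1
F4 | step 5 | (E)-N-tert-butyl imine of 7 | COc1ccc([C@H](C#C)Oc2cc(OCc3ccccc3)cc(OCc3ccccc3)c2/C=N/C(C)(C)C)cc1
F5 | step 5 | (E)-N-tert-butyl imine of 11 | COc1ccc([C@H](C#C[C@@H](O)c2ccc(OC(=O)OCc3ccccc3)cc2)Oc2cc(OCc3ccccc3)cc(OCc3ccccc3)c2/C=N/C(C)(C)C)cc1
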